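**Retrosynthetic overview**

1. Target: (13E)-8α-hydroxylabd-13-en-15-yl acetate. First cut: the C11–C12 single bond. It separates a C5 (E)-allyl half, electrophilic at C12 and made from prenyl acetate by E-selective allylic oxidation and carbonate formation, from a drimane C15 half that carries a radical at C11.
2. Enabling feature: the tertiary oxygen on C8 is γ to the exocyclic carbon C11, so both sit in the γ-lactone ring O8–C(=O)–C11–C9–C8 fused to ring B of commercial (+)-sclareolide. The lactone carbonyl carbon lies one atom beyond C11 and can leave as CO2, which puts the radical on C11 and frees the C8–OH; on the other side C12–C13=C14 is an allyl unit that nickel can hold as an η3-allyl.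
3. Second cut: the acyl–O8 bond of that lactone (saponification to the caesium hydroxy-carboxylate), so that the union is a decarboxylative C(sp3)–C(sp3) allylation that gives the target directly, without protecting groups.
4. Ring order: rings A and B are not built in the route; they come trans-fused from sclareolide with C5, C8, C9 and C10 already set. The only ring event is the opening of the temporary γ-lactone ring (step 3), whose carbonyl carbon is expelled in step 4.

Key step: step 4

Remark: the target is read as drawn, i.e. the normal labdane series (5S,8R,9R,10S in labdane numbering) with a 13E olefin; these four centres are those of commercial (+)-sclareolide, and labdane numbering is used for all atom positions.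

Step 1
Reactants: 1 prenyl acetate (3-methylbut-2-en-1-yl acetate)
Product: 2 (2E)-4-hydroxy-3-methylbut-2-en-1-yl acetate
Conditions: SeO2 (0.3 equiv), t-BuOOH (2.5 equiv), salicylic acid (0.1 equiv), CH2Cl2, 20 °C
Reagents that add atoms: selenium dioxide O=[Se]=O (catalytic oxygen carrier); tert-butyl hydroperoxide CC(C)(C)OO (terminal oxidant)
Why: Riley allylic oxidation in its catalytic form: ene reaction of SeO2 followed by [2,3]-sigmatropic shift of the allylseleninic acid should oxidise only the methyl group trans to the CH2OAc chain, so that the cyclic transition states set the E geometry of the trisubstituted olefin while the acetate is inert.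

Step 2
Reactants: 2 (2E)-4-hydroxy-3-methylbut-2-en-1-yl acetate
Product: 3 (2E)-4-acetoxy-2-methylbut-2-en-1-yl tert-butyl carbonate
Conditions: Boc2O (1.3 equiv), DMAP (0.1 equiv), CH2Cl2, 0 → 20 °C
Reagents that add atoms: di-tert-butyl dicarbonate CC(C)(C)OC(=O)OC(=O)OC(C)(C)C
Why: DMAP-catalysed O-acylation (carbonate formation) of the only free hydroxyl should give the mixed carbonate, which nickel ionises far faster than the acetate at the other allylic terminus; the olefin geometry is not touched.

Step 3
Reactants: 4 (+)-sclareolide, (3aR,5aS,9aS,9bR)-3a,6,6,9a-tetramethyldecahydronaphtho[2,1-b]furan-2(1H)-one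
Product: 5 caesium 2-[(1R,2R,4aS,8aS)-2-hydroxy-2,5,5,8a-tetramethyldecahydronaphthalen-1-yl]acetate (ring-opened sclareolide; 8α-OH free, carboxylate carbon attached to C11)
Conditions: CsOH·H2O (0.98 equiv), MeOH/H2O 4:1, 65 °C; evaporation, trituration with Et2O, drying in vacuo
Reagents that add atoms: caesium hydroxide [Cs+].[OH-]
Why: Saponification of the γ-lactone by acyl–oxygen cleavage: the C8–O bond is not broken and C9 is not acidic, so all four stereocentres are kept, and the caesium salt cannot re-close as long as it is not protonated.

Step 4
Reactants: 5 caesium 2-[(1R,2R,4aS,8aS)-2-hydroxy-2,5,5,8a-tetramethyldecahydronaphthalen-1-yl]acetate; 3 (2E)-4-acetoxy-2-methylbut-2-en-1-yl tert-butyl carbonate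
Product: 6 (2E)-5-[(1R,2R,4aS,8aS)-2-hydroxy-2,5,5,8a-tetramethyldecahydronaphthalen-1-yl]-3-methylpent-2-en-1-yl acetate (target)
Conditions: Ir[dF(CF3)ppy]2(dtbbpy)PF6 (2 mol%), NiCl2·glyme (10 mol%), 4,4′-di-tert-butyl-2,2′-bipyridine (12 mol%), 3 (1.5 equiv), degassed DMSO, blue LEDs (450 nm), 25 °C
Reagents that add atoms: none
Why: Proposed new method: dual iridium-photoredox/nickel decarboxylative C(sp3)–C(sp3) allylation, in which the excited Ir(III) catalyst oxidises the carboxylate of 5, the acyloxy radical loses CO2 to leave a primary radical on C11, Ni(0) ionises the tert-butyl carbonate of 3 to a syn-η3-allylnickel(II) spanning C12–C13–C14, this complex captures the radical, reductive elimination from Ni(III) at the unsubstituted terminus C12 forms C11–C12, and the reduced photocatalyst returns nickel to Ni(0). The closest known reaction types are the metallaphotoredox decarboxylative coupling of aliphatic carboxylic acids with alkyl halides and the nickel-catalysed reductive allylation of alkyl halides with allylic carbonates, which supply the two half-cycles joined here; new is their use on an unstabilised, neopentyl-type primary carboxylate together with an allylic carbonate. No ring is closed and no stereocentre is created: C5, C8, C9 and C10 come unchanged from 4 because the radical is confined to exocyclic C11 and the medium is neither acidic nor strongly basic, and the 13E geometry of 3 is carried through the syn-η3-allyl, whose syn/anti exchange would need η1-bonding at the substituted C14 whereas coupling occurs at C12. The step needs (i) ionisation of the carbonate and not of the allylic acetate, secured by the much faster oxidative addition of carbonates and the excess of 3, (ii) bond formation at C12 and not C14, secured by the unsubstituted allyl terminus, and (iii) C–C and not C–O coupling of the carboxylate, favoured because allyl carboxylates add back to Ni(0) and because the salt, unlike the free hydroxy acid, cannot close to the lactone. In this single operation the extra lactone carbon is expelled as CO2, the tertiary C8–OH appears without ever being protected, and the side chain arrives with its acetate, so that 6 should form directly.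

**Compound list**

1 | prenyl acetate (3-methylbut-2-en-1-yl acetate) | CC(=O)OCC=C(C)C | starting material
2 | (2E)-4-hydroxy-3-methylbut-2-en-1-yl acetate | CC(=O)OC/C=C(\C)CO | intermediate
3 | (2E)-4-acetoxy-2-methylbut-2-en-1-yl tert-butyl carbonate | CC(=O)OC/C=C(\C)COC(=O)OC(C)(C)C | intermediate
4 | (+)-sclareolide, (3aR,5aS,9aS,9bR)-3a,6,6,9a-tetramethyldecahydronaphtho[2,1-b]furan-2(1H)-one | O=C1C[C@@H]2[C@@]3(C)CCCC(C)(C)[C@@H]3CC[C@@]2(C)O1 | starting material
5 | caesium 2-[(1R,2R,4aS,8aS)-2-hydroxy-2,5,5,8a-tetramethyldecahydronaphthalen-1-yl]acetate | [Cs+].[O-]C(=O)C[C@@H]1[C@@]2(C)CCCC(C)(C)[C@@H]2CC[C@@]1(C)O | intermediate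
6 | (2E)-5-[(1R,2R,4aS,8aS)-2-hydroxy-2,5,5,8a-tetramethyldecahydronaphthalen-1-yl]-3-methylpent-2-en-1-yl acetate | CC(=O)OC/C=C(\C)CC[C@@H]1[C@@]2(C)CCCC(C)(C)[C@@H]2CC[C@@]1(C)O | target

**Step count and risks**

Total step count: 4. Longest linear sequence: 3 steps (1 → 2 → 3 → 6); the sclareolide branch 4 → 5 → 6 has 2 steps.

Steps most likely to fail:

Step 4 (carries the label). What may go wrong: oxidation of the unstabilised primary carboxylate may be too slow; the C11 radical may be lost by hydrogen abstraction, or by β-hydride elimination after capture on nickel; or the carboxylate may undergo C–O allylation followed by re-closure of the lactone. The fallback uses known reaction types only, sets out from 4 and comes back to the route at 6. The lactone carbon is removed by alkoxy-radical fragmentation instead of decarboxylation, and the union is done as a reductive cross-electrophile coupling. Half-reduction of 4 with DIBAL-H (CH2Cl2, −78 °C) should give the lactol (3aR,5aS,9aS,9bR)-3a,6,6,9a-tetramethyldodecahydronaphtho[2,1-b]furan-2-ol F1. Its hypoiodite, made with PhI(OAc)2/I2 under visible light (cyclohexane, 25 °C), should undergo β-scission of the bond between C11 and the lactol carbon and iodine capture (Suárez fragmentation) to give 11-iodo-drimane-8α-yl formate F2. Ammonolysis of the formate (NH3 in MeOH, 0 °C) should give 11-iodo-drimane-8α-ol F3. Nickel-catalysed reductive allylation of F3 with 3 (NiBr2·glyme, 4,4′-di-tert-butyl-2,2′-bipyridine, Zn, MgCl2, DMA, 25 °C) should then form the same C11–C12 bond and give 6.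

Step 1. What may go wrong: over-oxidation of the allylic alcohol to the enal, stalling at low conversion, and partial erosion of the E geometry. The fallback sets out from 1 and comes back at 2; the E-olefin is built by olefination instead of C–H oxidation. Ozonolysis of 1 (O3, CH2Cl2, −78 °C; then Me2S) should give 2-oxoethyl acetate F4. Wittig reaction with the stabilised ylide 2-(triphenylphosphoranylidene)propanal (toluene, 60 °C) should give (2E)-4-acetoxy-2-methylbut-2-enal F5, with the E geometry typical of stabilised ylides. Chemoselective reduction of the aldehyde (NaBH4, MeOH, −20 °C) should give 2.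

Step 3. What may go wrong: re-closure of the γ-lactone while the salt is concentrated and dried, or incomplete ring opening, so that lactone and moisture are carried into the water-sensitive nickel step. The fallback sets out from 4 and 2 and comes back at 6. The lactone stays closed during C–C bond formation, serves as the activating group for a polar alkylation, and is opened only in water-tolerant operations. Appel bromination of 2 (CBr4, PPh3, CH2Cl2, 0 °C) should give (2E)-4-bromo-3-methylbut-2-en-1-yl acetate F6. The lithium enolate of 4 (LDA, THF, −78 °C) should be alkylated at C11 by F6 to give 11-[(2E)-4-acetoxy-2-methylbut-2-en-1-yl]sclareolide F7 (either C11 epimer). KOH in aqueous MeOH (65 °C) should open the lactone and cleave the acetate to give potassium (4E)-6-hydroxy-2-[(1R,2R,4aS,8aS)-2-hydroxy-2,5,5,8a-tetramethyldecahydronaphthalen-1-yl]-4-methylhex-4-enoate F8, which is used without drying. Acridinium-photocatalysed hydrodecarboxylation (9-mesityl-10-phenylacridinium tetrafluoroborate, PhSSPh, CF3CH2OH, 450 nm) should give (13E)-labd-13-ene-8α,15-diol F9. Acetylation of the primary allylic alcohol only (Ac2O, pyridine, 0 °C) should give 6.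

**Further compounds**

F1 | step 4 | sclareolide lactol, (3aR,5aS,9aS,9bR)-3a,6,6,9a-tetramethyldodecahydronaphtho[2,1-b]furan-2-ol (both anomers) | OC1C[C@@H]2[C@@]3(C)CCCC(C)(C)[C@@H]3CC[C@@]2(C)O1
F2 | step 4 | 11-iodo-drimane-8α-yl formate, (1R,2R,4aS,8aS)-1-(iodomethyl)-2,5,5,8a-tetramethyldecahydronaphthalen-2-yl formate | IC[C@@H]1[C@@]2(C)CCCC(C)(C)[C@@H]2CC[C@@]1(C)OC=O
F3 | step 4 | 11-iodo-drimane-8α-ol, (1R,2R,4aS,8aS)-1-(iodomethyl)-2,5,5,8a-tetramethyldecahydronaphthalen-2-ol | IC[C@@H]1[C@@]2(C)CCCC(C)(C)[C@@H]2CC[C@@]1(C)O
F4 | step 1 | 2-oxoethyl acetate | CC(=O)OCC=O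
F5 | step 1 | (2E)-4-acetoxy-2-methylbut-2-enal | CC(=O)OC/C=C(\C)C=O
F6 | step 3 | (2E)-4-bromo-3-methylbut-2-en-1-yl acetate | CC(=O)OC/C=C(\C)CBr
F7 | step 3 | 11-[(2E)-4-acetoxy-2-methylbut-2-en-1-yl]sclareolide (C11 epimers) | O=C1C(C/C(C)=C/COC(C)=O)[C@@H]2[C@@]3(C)CCCC(C)(C)[C@@H]3CC[C@@]2(C)O1
F8 | step 3 | potassium (4E)-6-hydroxy-2-[(1R,2R,4aS,8aS)-2-hydroxy-2,5,5,8a-tetramethyldecahydronaphthalen-1-yl]-4-methylhex-4-enoate (C2 epimers) | [K+].[O-]C(=O)C(C/C(C)=C/CO)[C@@H]1[C@@]2(C)CCCC(C)(C)[C@@H]2CC[C@@]1(C)O
F9 | step 3 | (13E)-labd-13-ene-8α,15-diol | OC/C=C(\C)CC[C@@H]1[C@@]2(C)CCCC(C)(C)[C@@H]2CC[C@@]1(C)O
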